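(The data stem from a simulated flask from invented constants; noise was put on by code.)

The easy step comes first: I reckon the capping by hand before I charge the next flask.

| flask | first end groups | second end groups | one-sided end groups | remark | time |
|---|---|---|---|---|---|
| cedar | 1.5 M (in portions, 3) | 0.74 equiv | 0.075 M | run made earlier; portions every 40 min |  |
| alder | 1.5 M (in portions, 3) | 1.7 equiv | 0.075 M | run made earlier; portions every 40 min |  |
| birch | 2.2 M (in portions, 3) | 1.1 equiv | 0.075 M | run made earlier; portions every 40 min |  |
| flask | 1.5 M (in portions, 3) | 1.10 equiv | 0.0750 M | the portions of first end groups follow each other after 40 min, the first at the start | 20 h |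

- cedar (time / h: links / %, capped ends / %, first end groups / %): 0.833: 25.3, 6.7, 32.2; 2.50: 58.4, 6.5, 20.8; 5.00: 68.3, 4.7, 9.5; 6.00: 67.6, 5.4, 7.9; 10.0: 70.2, 5.0, 3.9; 12.0: 70.1, 4.6, 2.9; 15.0: 74.4, 4.4, 2.6
- alder (time / h: links / %, capped ends / %, first end groups / %): 2.50: 87.8, 7.2, 1.6; 5.00: 91.6, 5.9, 0; 6.00: 91.5, 5.2, 0; 10.0: 90.5, 3.2, 0; 12.0: 91.7, 5.3, 1.6; 15.0: 91.8, 3.5, 2.0
- birch (time / h: links / %, capped ends / %, first end groups / %): 1.33: 52.9, 1.9, 6.1; 4.00: 86.0, 4.6, 2.5; 8.00: 90.7, 5.5, 0; 12.0: 88.8, 2.6, 0; 15.0: 88.5, 2.5, 0.1

(each reading ± 1 percentage point)

- the reaction counts as stopped when no species that holds the first end groups changes by six tenths of a point or more over the second half of the time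

1. at 20 h, what has stopped the reaction, if anything has (the second end groups has run out first / it is still moving / all of the first end groups has reacted)
2. amount of links at 20 h, in percent of the first end groups charged
3. amount of capped ends at 20 h, in percent of the first end groups charged

The flask takes its first end groups in 3 portions. The first portion holds 0.500 M, more than the 0.0750 M of one-sided end groups, so these are the limiting reagent of the capping. The cedar run shows a quick capping. At 0.833 h its capped ends read 6.7%, above their last reading of 4.4%, while its links read 25.3%, a third of their last reading.

So I treat the capping as over early and use one rule, which holds once the one-sided end groups have reacted: capped ends, in percent of the first end groups charged, equal the capping share, c(one-sided end groups) divided by c(first end groups) charged, here 5.00%. The readings test it. The birch run has a share of 3.41%, and its capped ends average 3.42%. Cedar and alder both have a share of 5.00%. They average 5.33% and 5.05%, though second end groups go from 0.74 equiv to 1.7 equiv between them. My decision is to leave c(one-sided end groups) at 0.0750 M and commit to 5.00% of capped ends at 20 h. For links I have no reckoning of my own.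

The forecast says: all of the first end groups has reacted. It gives links 88% (85.5% to 90.5%) and capped ends 4.2% (3% to 5%), noting “The capper is 5% of A charged here”. My figure differs from its central value, above it.

The flask gives: all of the first end groups has reacted. Links come to 86.5% and capped ends to 5.00%, and both lie within the forecast's ranges. In the flask, one-sided end groups already stand at 0% of their own charge at 1.33 h. The flask's capped ends equal the capping share of 5.00%, which puts them on the upper edge of the forecast's range, 5%.

    first end groups + second end groups → links (k = 0.0280 /M/min)
    first end groups + one-sided end groups → capped ends (k = 0.840 /M/min)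
    2 first end groups → self-condensation product (k = 0.00410 /M/min)

Take a second flask with 0.60 M of first end groups, 1.10 equiv of second end groups and 0.0750 M of one-sided end groups. Its first portion holds 0.200 M, still more than the one-sided end groups, and its capping share is 12.5%. The computed flask gives 12.5% of capped ends.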